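## Analysis of the target

The target is a 1H-indole, a benzene ring fused through C3a–C7a to a pyrrole ring, and it has no stereocentre. Only one benzenoid carbon, C4, still carries hydrogen: C5 and C7 bear bromine, and C6, the carbon between them, bears the methoxy group. The pyrrole ring carries the third bromine at C3 and keeps N1–H and C2–H. The 3-bromoindole unit with a free N–H is the fragile part (sensitive to acid, light and oxidants, and able to lose its halogen), so the C3–Br bond belongs in the last step. The aryl bromides, once present, rule out dissolving-metal steps and late palladium chemistry. The difficulty is the unbroken C5–C6–C7 array next to the ring nitrogen: on a preformed 6-methoxyindole an electrophile would go to C3 and C2 before it reached C7, which is squeezed between the methoxy group and N1. The strategy rests on two facts: the oxygen-bearing C6 lies between C5 and C7, and C7 is bonded to C7a, the carbon that carries nitrogen. A benzene ring generated as a C6–C7 aryne inside an N-sulfonyl indoline, with nitrogen on C7a and a silyl group on C5, should accept an oxygen nucleophile only at C6; the silyl group then marks C5 for ipso-bromination, and C7 is left as the one free position ortho to the ether.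

## Retrosynthetic reasoning

**C3–Br.** The C3–Br bond of the target 15 is cut first, which leads back to 5,7-dibromo-6-methoxy-1H-indole 14. C3 is the most nucleophilic carbon of a free indole, so this halogen can be placed last and selectively, and the sensitive 3-bromoindole never has to survive another step.

**N1–S.** Indole 14 is traced to its N-tosyl derivative 13, 5,7-dibromo-6-methoxy-1-tosyl-1H-indole (tosyl = 4-methylbenzenesulfonyl). A sulfonyl group on an indole nitrogen leaves under mild base, because the indolide is a good leaving group. On an indoline nitrogen it would need a reducing metal, which the two C–Br bonds would not tolerate. The sulfonyl group is therefore removed only after the five-membered ring has been aromatised.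

**C2=C3.** The C2=C3 double bond of 13 is taken back to the C2–C3 single bond of 5,7-dibromo-6-methoxy-1-tosylindoline 12. The indoline oxidation level is what the key step delivers, since its tether is a saturated two-carbon chain. It is also the level at which the benzene ring is the only π system open to an electrophile. The forward step is a dehydrogenation driven by the gain of pyrrole aromaticity.

**C5–Br and C7–Br.** Both bonds of 12 are cut back to 6-methoxy-1-tosyl-5-(trimethylsilyl)indoline 10, through the monobromide 5-bromo-6-methoxy-1-tosylindoline 11. C5 is para to nitrogen, ortho to the methoxy group and carries silicon, so the first electrophile should replace the silyl group. C7 is then the only position ortho to the ether and ortho to nitrogen, while C4 is meta to both donors. The substitution pattern is thus written into 10 and does not depend on a delicate choice between similar C–H positions.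

**Key disconnection: C6–O, C4–C5 and C3a–C7a.** In 10 the C6–O bond and the C7–H bond are removed to give the aryne 9, 1-tosyl-5-(trimethylsilyl)-6,7-didehydroindoline. Cutting C4–C5 and C3a–C7a of 9 then opens both rings to the acyclic triyne 7, N-(but-3-yn-1-yl)-4-methyl-N-[4-(trimethylsilyl)buta-1,3-diyn-1-yl]benzenesulfonamide; the oxygen comes from methanol 8. This cut is preferred because one thermal, reagent-free step builds the benzene ring, the five-membered ring and the C6–O bond. It also leaves C7 unsubstituted and C5 silylated, exactly as the later brominations need. The forward reaction has to achieve the cycloisomerisation of an ynamide 1,3-diyne with an unactivated terminal alkyne, and the addition of methanol with oxygen at C6 and not at C7.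

**N–C(sp).** Triyne 7 is cut at the bond between nitrogen and the diyne into the sulfonamide 3, N-(but-3-yn-1-yl)-4-methylbenzenesulfonamide, and 1-bromo-4-(trimethylsilyl)buta-1,3-diyne 6. Copper-catalysed N-alkynylation forms this bond directly and convergently. The forward step must couple at nitrogen and leave the terminal alkyne of 3 alone.

**Building blocks.** Sulfonamide 3 comes from but-3-yn-1-amine 1 and 4-toluenesulfonyl chloride 2 by N–S bond formation. Bromodiyne 6 comes from 1,4-bis(trimethylsilyl)buta-1,3-diyne 4 by exchange of one silyl group for bromine through the lithium acetylide 5. The remaining silyl group stabilises the diyne terminus and later becomes the C5 marker.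

## Alternatives that were turned down

**Alternative 1:** The pyrrole ring is cut at N1–C2 and N1–C7a. This leads to the symmetric quinol aldehyde (3,5-dibromo-1-hydroxy-4-oxocyclohexa-2,5-dien-1-yl)acetaldehyde A2 and ammonia A3.
- Forward key step: A3 would condense with the aldehyde and add to one of the two equivalent enone β-carbons; two dehydrations would give 5,7-dibromo-1H-indol-6-ol A1. O-Methylation and C3 bromination would finish the synthesis.
- For it: both ring bromines come from a symmetric double ortho-bromination of a para-substituted phenol, so there is no regiochemical question. Either enone arm gives the same product, no nitrogen protecting group is needed, and the sequence is probably shorter than the chosen one.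
- Against it: A2 is a β-hydroxy aldehyde on a quinol carbon and is set up for retro-aldol fragmentation to a quinone under the basic conditions of its own key step. The conjugate addition also creates an amine β to a carbon that carries bromine next to a carbonyl group; loss of bromide from this arrangement (aziridine formation or dehydrobromination to an amino-enone) is a familiar exit, so the C7 bromine is at risk in the ring-forming step itself.
- Comparison: this alternative is stronger on step economy and on the placement of the ring bromines. The chosen strategy offers a key step whose reactive intermediate carries no halogen and whose precursor is a stable, neutral triyne, with the bromines introduced afterwards at positions fixed by the silyl group and the two donors.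

**Alternative 2:** The benzene ring is cut at C7–C7a and C3a–C4. This gives 3,5-dibromo-4-methoxy-2H-pyran-2-one A5 as the diene and tert-butyl 2,3-dihydro-1H-pyrrole-1-carboxylate A6 as the 2π partner.
- Forward key step: a thermal [4+2] cycloaddition followed by a decarboxylative cycloreversion would give the cis-fused diene tert-butyl cis-5,7-dibromo-6-methoxy-2,3,3a,7a-tetrahydroindole-1-carboxylate A4 (racemic; both stereocentres are lost on aromatisation). Two dehydrogenations, carbamate removal and C3 bromination would follow.
- For it: all three benzenoid substituents arrive in place on one small building block. The polarity match is correct, since the nucleophilic β-carbon of A6 should bond to the electrophilic C6 of A5, and dibromopyranones are established dienes.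
- Against it: the 4-methoxy group makes A5 a vinylogous carbonate and raises its LUMO, so its reaction with the electron-rich A6 should be sluggish. A5 itself needs a separate multi-step preparation. In A4 the carbamate nitrogen on C7a is allylic and sits next to C3a–H, so aromatisation by β-elimination of nitrogen (opening to an arylethyl carbamate) competes with the oxidation that is needed. Two oxidation levels have to be removed after the key step, against one in the chosen route.
- Comparison: this alternative is at least as strong on the certainty of the bromine positions. It is weaker on redox economy and on the survival of the C7a–N bond. The chosen strategy gives an aromatic ring directly from its key step.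

**Alternative 3:** The pyrrole ring is cut at the C2=C3 double bond. This leads to N-(2,4-dibromo-6-formyl-3-methoxyphenyl)formamide A8.
- Forward key step: low-valent titanium (from TiCl3 and zinc dust) would couple the aldehyde carbon with the formamide carbon in a McMurry-type oxo-amide coupling to give 5,7-dibromo-6-methoxy-1H-indole A7, the same compound as 14 of the chosen route. C3 bromination would finish.
- For it: in the aniline precursor of A8 the amino and methoxy groups direct bromine cooperatively to the two required positions, no nitrogen protecting group is needed, and the route reaches the penultimate indole in clearly fewer steps than the chosen one.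
- Against it: an aldehyde paired with a formamide is the least favourable case for this coupling, because the aldehyde can homocouple to a pinacol or stilbene faster than it cross-couples with the poorly electrophilic formamide carbonyl. The low-valent metal is used in large excess at reflux in the presence of two aryl bromides, one of them ortho to nitrogen, so reductive loss of bromine is a concern. N-Formylation of an aniline flanked by bromine and a formyl-bearing carbon is also hindered.
- Comparison: this alternative is stronger on step count and on regiochemical certainty, and would be the pragmatic choice if the titanium coupling tolerates the substrate. The chosen strategy offers a ring construction that needs no reductant near C–Br bonds. It is also modular: another alcohol in the key step or another electrophile at the silylated C5 would give analogues.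

Key step: step 4

Assumption: but-3-yn-1-amine 1 is used as the free base (its hydrochloride would only need one more equivalent of Et3N), and the 150 °C quoted for step 4 is an estimate for an unactivated terminal alkyne as the 2π partner.

## Route

**Step 1**
Reactants: 1 but-3-yn-1-amine; 2 4-toluenesulfonyl chloride
Product: 3 N-(but-3-yn-1-yl)-4-methylbenzenesulfonamide
Conditions: Et3N (1.5 equiv), CH2Cl2, 0 °C to rt
Reagents that add atoms: none
Why: N-Sulfonylation of a primary amine: the amine attacks sulfur and Et3N takes up HCl. The terminal alkyne is a bystander, and the remaining acidic N–H is the handle for step 3.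

**Step 2**
Reactants: 4 1,4-bis(trimethylsilyl)buta-1,3-diyne
Product: 6 1-bromo-4-(trimethylsilyl)buta-1,3-diyne, via lithium 4-(trimethylsilyl)buta-1,3-diyn-1-ide 5 (not isolated)
Conditions: MeLi·LiBr (1.0 equiv), THF, rt; then NBS (1.05 equiv), −78 °C to 0 °C; product kept cold and used promptly
Reagents that add atoms: N-bromosuccinimide, O=C1CCC(=O)N1Br
Why: Nucleophilic cleavage of one alkynyl–silicon bond gives the lithium acetylide 5, whose negative charge shields the second silyl group from attack, so mono-exchange is expected. Halogenation of the metal acetylide with NBS then gives the 1-bromoalkyne; both operations are standard acetylide chemistry.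

**Step 3**
Reactants: 3 N-(but-3-yn-1-yl)-4-methylbenzenesulfonamide; 6 1-bromo-4-(trimethylsilyl)buta-1,3-diyne
Product: 7 N-(but-3-yn-1-yl)-4-methyl-N-[4-(trimethylsilyl)buta-1,3-diyn-1-yl]benzenesulfonamide
Conditions: CuSO4·5H2O (10 mol%), 1,10-phenanthroline (20 mol%), K2CO3 (2 equiv), toluene, 65 °C
Reagents that add atoms: none
Why: Copper-catalysed N-alkynylation of a sulfonamide with a 1-bromoalkyne (Ullmann-type C(sp)–N coupling), a standard entry to ynamides that also accepts bromodiynes. The sulfonamide N–H is far more acidic than the alkyl acetylene C–H, so carbonate in toluene should deliver only the amidate to copper and C–C coupling at the free alkyne should stay minor. The temperature is far below that at which 7 cycloisomerises.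

**Step 4**
Reactants: 7 N-(but-3-yn-1-yl)-4-methyl-N-[4-(trimethylsilyl)buta-1,3-diyn-1-yl]benzenesulfonamide; 8 methanol
Product: 10 6-methoxy-1-tosyl-5-(trimethylsilyl)indoline, via 1-tosyl-5-(trimethylsilyl)-6,7-didehydroindoline 9 (not isolated)
Conditions: MeOH as solvent (0.01 M in 7), steel pressure vessel, 150 °C
Reagents that add atoms: none
Why: On heating, the 1,3-diyne of 7 (4π) and the tethered terminal alkyne (2π) should combine in an intramolecular hexadehydro-Diels–Alder cycloisomerisation, most likely stepwise through a diradical: the C3a–C7a bond forms first and closes the five-membered ring in a 5-exo-dig sense across the three-atom N1–C2–C3 tether, and the C4–C5 bond then closes the six-membered ring as the second σ bond of the formal [4+2] process, which leaves the strained in-plane C6–C7 π bond of aryne 9. The closest known reaction type is the thermal cycloisomerisation of ynamide-tethered tri- and tetraynes to indoline-fused arynes that are trapped in the same flask by O–H nucleophiles. Methanol adds across the strained bond with O–C6 bond formation and proton delivery to C7; this addition is of higher order in alcohol than the competing transfer of two hydrogen atoms from the alcohol to the aryne, so neat methanol should favour the ether over the reduced arene. The selectivity needed is oxygen at C6 and not at C7, and three features of 9 point the same way: the σ-withdrawing nitrogen on C7a stabilises negative charge building at C7, the fused five-membered ring pinches the internal angle at C7 and widens that at C6, and the electropositive silyl group on C5 widens the angle at C6 further, so the small nucleophile should attack C6. No stereocentre is formed. High dilution keeps bimolecular reactions of 7 and 9 in check, and the silyl cap keeps the diyne terminus from reacting with itself.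

**Step 5**
Reactants: 10 6-methoxy-1-tosyl-5-(trimethylsilyl)indoline
Product: 12 5,7-dibromo-6-methoxy-1-tosylindoline, via 5-bromo-6-methoxy-1-tosylindoline 11 (not isolated)
Conditions: Br2 (2.2 equiv), AcOH, rt to 40 °C
Reagents that add atoms: bromine, BrBr
Why: Two electrophilic aromatic substitutions: the first bromine replaces silicon at C5 by ipso attack (arenium ion stabilised by the β-silicon, the para nitrogen and the ortho methoxy group), the second enters C7, the only free position ortho to the methoxy group and also ortho to nitrogen, while C4 is meta to both donors. At the indoline level there is no pyrrole double bond to compete.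

**Step 6**
Reactants: 12 5,7-dibromo-6-methoxy-1-tosylindoline
Product: 13 5,7-dibromo-6-methoxy-1-tosyl-1H-indole
Conditions: DDQ (2 equiv), PhCl, 120 °C
Reagents that add atoms: none
Why: Quinone dehydrogenation of an N-sulfonylindoline to the indole: DDQ abstracts hydride from the benzylic C3, loss of the C2 proton follows, and the gain of pyrrole aromaticity drives the reaction. Aryl bromides, ether and sulfonamide are inert to DDQ.

**Step 7**
Reactants: 13 5,7-dibromo-6-methoxy-1-tosyl-1H-indole
Product: 14 5,7-dibromo-6-methoxy-1H-indole
Conditions: KOH (5 equiv), THF/MeOH/H2O, 50 °C
Reagents that add atoms: none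
Why: Base-mediated cleavage of an N-sulfonylindole: hydroxide attacks sulfur and the indolide, a good leaving group made better by the two bromines, departs. This non-reducing deprotection leaves the C–Br bonds untouched, which is the reason for aromatising before removing the tosyl group.

**Step 8**
Reactants: 14 5,7-dibromo-6-methoxy-1H-indole
Product: 15 3,5,7-tribromo-6-methoxy-1H-indole
Conditions: NBS (1.0 equiv), DMF, −20 °C to 0 °C, dark
Reagents that add atoms: N-bromosuccinimide, O=C1CCC(=O)N1Br
Why: Electrophilic bromination of a free indole at C3, its most nucleophilic, enamine-like position, with one equivalent of NBS at low temperature. The benzene ring has only the deactivated C4–H left, and C2 should react only with excess reagent.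

## Compound list

1 | but-3-yn-1-amine | C#CCCN | starting material
2 | 4-toluenesulfonyl chloride | Cc1ccc(cc1)S(=O)(=O)Cl | starting material
3 | N-(but-3-yn-1-yl)-4-methylbenzenesulfonamide | C#CCCNS(=O)(=O)c1ccc(C)cc1 | intermediate
4 | 1,4-bis(trimethylsilyl)buta-1,3-diyne | C[Si](C)(C)C#CC#C[Si](C)(C)C | starting material
5 | lithium 4-(trimethylsilyl)buta-1,3-diyn-1-ide | [Li]C#CC#C[Si](C)(C)C | intermediate
6 | 1-bromo-4-(trimethylsilyl)buta-1,3-diyne | BrC#CC#C[Si](C)(C)C | intermediate
7 | N-(but-3-yn-1-yl)-4-methyl-N-[4-(trimethylsilyl)buta-1,3-diyn-1-yl]benzenesulfonamide | C#CCCN(C#CC#C[Si](C)(C)C)S(=O)(=O)c1ccc(C)cc1 | intermediate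
8 | methanol | CO | starting material
9 | 1-tosyl-5-(trimethylsilyl)-6,7-didehydroindoline | Cc1ccc(cc1)S(=O)(=O)N1CCC2=C1C#CC(=C2)[Si](C)(C)C | intermediate
10 | 6-methoxy-1-tosyl-5-(trimethylsilyl)indoline | COc1cc2N(S(=O)(=O)c3ccc(C)cc3)CCc2cc1[Si](C)(C)C | intermediate
11 | 5-bromo-6-methoxy-1-tosylindoline | COc1cc2N(S(=O)(=O)c3ccc(C)cc3)CCc2cc1Br | intermediate
12 | 5,7-dibromo-6-methoxy-1-tosylindoline | COc1c(Br)c2N(S(=O)(=O)c3ccc(C)cc3)CCc2cc1Br | intermediate
13 | 5,7-dibromo-6-methoxy-1-tosyl-1H-indole | COc1c(Br)c2n(S(=O)(=O)c3ccc(C)cc3)ccc2cc1Br | intermediate
14 | 5,7-dibromo-6-methoxy-1H-indole | COc1c(Br)c2[nH]ccc2cc1Br | intermediate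
15 | 3,5,7-tribromo-6-methoxy-1H-indole | COc1c(Br)cc2c(Br)c[nH]c2c1Br | target

## Step count and least certain steps

Total step count: 8. Longest linear sequence: 7 steps (steps 1, 3, 4, 5, 6, 7 and 8 from 1; step 2 is a one-step side branch that supplies 6).

**Step 4 (key step).**
- What may go wrong: the cycloisomerisation may be too slow at temperatures that 7 survives. The 2π partner is a terminal, non-conjugated alkyne and lacks a substituent that would stabilise the radical centre formed in the first bond-forming event. During long heating in methanol, solvolysis of the ynamide, cleavage of the alkynyl–silicon bond and diversion of the aryne by hydrogen transfer from the alcohol may compete.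
- Mitigating point: loss of the silyl group alone would not be fatal, because a C5–H indoline would still be brominated at C5 and C7 and would converge on 12.
- Fallback (from 7, back at 10): 7 would be heated in 1,2-dichlorobenzene (0.01 M, 180 °C) with acetic acid (10 equiv). The acid adds to aryne 9 as a monomer and cannot transfer two hydrogens, and the inert high-boiling solvent allows a higher temperature without pressure. This should give 1-tosyl-5-(trimethylsilyl)indolin-6-yl acetate F1. Methanolysis with K2CO3 in MeOH at rt would give 1-tosyl-5-(trimethylsilyl)indolin-6-ol F2, and O-methylation with MeI and K2CO3 in acetone would return to 10.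

**Step 3.**
- What may go wrong: coupling at carbon instead of nitrogen. A copper acetylide formed from the terminal alkyne of 3 could attack bromodiyne 6 in a Cadiot–Chodkiewicz-type reaction or dimerise oxidatively, and so consume both partners.
- Fallback (from 3, back at 12): the alkyne C–H would be masked first. Treating 3 with n-BuLi (2.1 equiv) and Me3SiCl in THF at −78 °C, with an aqueous work-up that cleaves the N–Si bond, would give 4-methyl-N-[4-(trimethylsilyl)but-3-yn-1-yl]benzenesulfonamide F3. Coupling of F3 with 6 under the conditions of step 3 would give 4-methyl-N-[4-(trimethylsilyl)but-3-yn-1-yl]-N-[4-(trimethylsilyl)buta-1,3-diyn-1-yl]benzenesulfonamide F4. K2CO3 in MeOH/THF at 0 °C would remove both silyl groups to give N-(buta-1,3-diyn-1-yl)-N-(but-3-yn-1-yl)-4-methylbenzenesulfonamide F5, which would be handled only in dilute solution. Heating F5 in methanol as in step 4 should give, through the aryne 1-tosyl-6,7-didehydroindoline F6, 6-methoxy-1-tosylindoline F7. The nitrogen on C7a and the ring fusion alone would direct oxygen to C6. Bromination of F7 with Br2 (2.1 equiv) in AcOH, first at C5 (para to nitrogen, ortho to the ether) and then at C7, would return to 12.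

**Step 5.**
- What may go wrong: the second bromination may stall or stray. C7 lies between the methoxy group and the bulky N-sulfonyl group, and the ring is already deactivated by the C5 bromine, so incomplete conversion or attack at C4 may give mixtures.
- Fallback (from 10, back at 14): the sulfonyl group would be removed while no C–Br bond is present. Mg turnings in MeOH with sonication at rt would give 6-methoxy-5-(trimethylsilyl)indoline F8. The free aniline-type nitrogen activates C5 (para, ipso to silicon) and C7 (ortho) strongly, so benzyltrimethylammonium tribromide (2 equiv) with CaCO3 in CH2Cl2/MeOH at rt should give 5,7-dibromo-6-methoxyindoline F9. Dehydrogenation of this free indoline with MnO2 in CH2Cl2 at rt would lead to 14 and bypass steps 6 and 7.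

**Step 6.**
- What may go wrong: hydride abstraction from C3 may be slow. The nitrogen lone pair is tied up by the sulfonyl group, the two bromines withdraw electron density, and the methoxy group, twisted between them, gives little help. Prolonged heating with DDQ may then lead to degradation.
- Fallback (from 12, back at 13): radical benzylic bromination with NBS (1.1 equiv) and AIBN (cat.) in PhCF3 at reflux would give racemic 3,5,7-tribromo-6-methoxy-1-tosylindoline F10. E2 elimination of HBr with DBU in toluene at 80 °C would give 13. Stray bromination of the tosyl methyl group would be of no consequence, since that group is removed in step 7.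

## Further compounds

F1 | step 4 | 1-tosyl-5-(trimethylsilyl)indolin-6-yl acetate | CC(=O)Oc1cc2N(S(=O)(=O)c3ccc(C)cc3)CCc2cc1[Si](C)(C)C
F2 | step 4 | 1-tosyl-5-(trimethylsilyl)indolin-6-ol | Oc1cc2N(S(=O)(=O)c3ccc(C)cc3)CCc2cc1[Si](C)(C)C
F3 | step 3 | 4-methyl-N-[4-(trimethylsilyl)but-3-yn-1-yl]benzenesulfonamide | C[Si](C)(C)C#CCCNS(=O)(=O)c1ccc(C)cc1
F4 | step 3 | 4-methyl-N-[4-(trimethylsilyl)but-3-yn-1-yl]-N-[4-(trimethylsilyl)buta-1,3-diyn-1-yl]benzenesulfonamide | C[Si](C)(C)C#CCCN(C#CC#C[Si](C)(C)C)S(=O)(=O)c1ccc(C)cc1
F5 | step 3 | N-(buta-1,3-diyn-1-yl)-N-(but-3-yn-1-yl)-4-methylbenzenesulfonamide | C#CCCN(C#CC#C)S(=O)(=O)c1ccc(C)cc1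
F6 | step 3 | 1-tosyl-6,7-didehydroindoline | Cc1ccc(cc1)S(=O)(=O)N1CCC2=C1C#CC=C2
F7 | step 3 | 6-methoxy-1-tosylindoline | COc1ccc2CCN(c2c1)S(=O)(=O)c1ccc(C)cc1
F8 | step 5 | 6-methoxy-5-(trimethylsilyl)indoline | COc1cc2NCCc2cc1[Si](C)(C)C
F9 | step 5 | 5,7-dibromo-6-methoxyindoline | COc1c(Br)c2NCCc2cc1Br
F10 | step 6 | 3,5,7-tribromo-6-methoxy-1-tosylindoline (racemic) | COc1c(Br)c2N(S(=O)(=O)c3ccc(C)cc3)CC(Br)c2cc1Br
A1 | alternative 1 | 5,7-dibromo-1H-indol-6-ol | Oc1c(Br)cc2cc[nH]c2c1Br
A2 | alternative 1 | (3,5-dibromo-1-hydroxy-4-oxocyclohexa-2,5-dien-1-yl)acetaldehyde | O=CCC1(O)C=C(Br)C(=O)C(Br)=C1
A3 | alternative 1 | ammonia | N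
A4 | alternative 2 | tert-butyl cis-5,7-dibromo-6-methoxy-2,3,3a,7a-tetrahydroindole-1-carboxylate (racemic, one enantiomer drawn) | CC(C)(C)OC(=O)N1CC[C@H]2C=C(Br)C(OC)=C(Br)[C@@H]12
A5 | alternative 2 | 3,5-dibromo-4-methoxy-2H-pyran-2-one | COC1=C(Br)C(=O)OC=C1Br
A6 | alternative 2 | tert-butyl 2,3-dihydro-1H-pyrrole-1-carboxylate | CC(C)(C)OC(=O)N1CCC=C1
A7 | alternative 3 | 5,7-dibromo-6-methoxy-1H-indole | COc1c(Br)cc2cc[nH]c2c1Br
A8 | alternative 3 | N-(2,4-dibromo-6-formyl-3-methoxyphenyl)formamide | O=CNc1c(Br)c(OC)c(Br)cc1C=O
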